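Slowness at the start is the trouble in these flasks: catalyst must first be made from precatalyst, while substrate already reacts with partner without it.

the same everywhere: precatalyst 1 mol%; time 40 h

| charge | substrate | partner | remark |
|---|---|---|---|
| summer | 11 mM | 2.50 equiv (fed, over 8.0 h) | all else is in the flask from the start; the feed brings no volume worth counting |
| dawn | 11 mM | 2.50 equiv | everything together at the start |
| spring | 11 mM | 2.50 equiv (in portions, 3, over 8.0 h) | first portion at the start, last at 8.0 h |
| winter | 11 mM (fed, over 8.0 h) | 2.50 equiv | all else is in the flask from the start; the feed brings no volume worth counting |

    substrate + partner + catalyst → catalyst + target (k1 = 52800 /M²/h)
    partner + precatalyst → catalyst + spent reagent (k2 = 3.81 /M/h)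
    substrate + partner → uncatalysed product (k3 = 3.40 /M/h)

- the flask with the highest share of target in target plus uncatalysed product ("all alike" if they lie within 1.5 percentage points) (summer / dawn / spring / winter / all alike)
- share of target in target plus uncatalysed product at the end, summer
- share of target in target plus uncatalysed product at the end, dawn
- share of target in target plus uncatalysed product at the end, spring
- share of target in target plus uncatalysed product at the end, winter

Follow one substrate molecule, the limiting reagent here. It leaves by the catalysed step or the uncatalysed one. Each rate holds [substrate] and [partner] once, so those cancel and its odds are set by [catalyst]: the share to target is the catalysed rate constant times [catalyst], over that same term plus the uncatalysed constant. This is a selectivity factor written as a share. With the whole charge awake it comes to 63.1%, the full fork share.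

In the first instants [catalyst] is nil, so the fork sends substrate to uncatalysed product. In dawn, with [partner] held at its charge, precatalyst has a half-life of 6.62 h and substrate one of 7.4 h by the uncatalysed step alone, so on these starting figures catalyst wakes a little faster and substrate reacts beside partly woken catalyst. Later in dawn the odds improve as catalyst wakes, while substrate goes down at the same time.

My own reckoning takes a typical dawn molecule to meet half the charge, which gives 46.1%. Partner also stands once in the waking step, so feeding it slows each race alike, whereas winter's substrate feed lasts 8.0 h, longer than that waking half-life, so its late substrate should meet catalyst woken meanwhile.

The forecast names winter, with 47.8% there against 38.9%, 38.9% and 38.9% for summer, dawn and spring, holding that “dosing partner just rescales the clock”. Its dawn figure is lower than mine.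

The flask gives 38.7%, 38.7% and 38.7% for summer, dawn and spring, and 48.2% for winter. After 8.00 h, catalyst stood at 54.6% of its charge in winter and 31.5% in summer, which puts the fork share at that moment at 48.3% and 35.0%, both under 63.1%. The spring share moves by 5 points with precatalyst at 0.76 mol% or 1.3 mol%, the other amounts and the time held, and a run there would part from the forecast's spring figure.

A winter flask with 6.20 equiv of partner keeps the same full fork share, 63.1%, since [partner] cancels from it. That flask gives 54.4%, under the full fork share.

The numbers belong to no real substance, and the outcome is calculated.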